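Everything rests on replacing the C3a–C8a fusion bond of the hydroazulene by a C4–C8a bond. This turns the target core into a cis-decalin that is three steps from a commercial enantiopure octalone. The key step exploits the fact that oxygen-bearing C4 of the seven-membered ring is the neighbour of C3a of the cyclopentane. In an all-cis decalin-1,2,8a-triol 1-mesylate the quaternary carbon shifts from the carbinol carbon to the mesylate carbon. One operation contracts one cyclohexane to the cyclopentane, expands the other to the cycloheptanone, sets C3a by inversion and leaves the C3 carbinol beta to the C4 ketone, ready for a directed redox esterification.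

Key step: step 4

Numbering: hydroazulenes carry the azulene numbering of the target. C3 is the ester carbon with isopropyl, C3a the ring-fusion CH, C4 the carbinol, C5=C6(CH3) the alkene, C7 the ketone, C8 the CH2 and C8a the quaternary carbon. Decalins carry naphthalene numbering. β is the face of the angular methyl group.

Assumption: the structure is taken at face value, with the acyl group on the tertiary O-3 and O-4 free. Base is therefore avoided once the ester is in place, because acyl migration to O-4 is downhill. Octalone 1 and aldehyde 11 are taken as catalogue chemicals.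

Step 1
Reactants: 1 (S)-4a-methyl-4,4a,5,6,7,8-hexahydronaphthalen-2(3H)-one
Product: 2 (2R,4aS)-4a-methyl-2-(propan-2-yl)-2,3,4,4a,5,6,7,8-octahydronaphthalen-2-ol (2β-OH and 2α-isopropyl)
Conditions: i-PrMgCl, LaCl3·2LiCl, THF, 0 °C; then H2O
Reagents that add atoms: isopropylmagnesium chloride, CC(C)[Mg]Cl
Why: 1,2-Grignard addition to the enone, kept free of enolisation and hydride transfer by the oxophilic lanthanum salt, in which the nucleophile enters axially from the α face, anti to the angular methyl group, so that the new carbinol carbon carries β-OH and α-isopropyl.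

Step 2
Reactants: 2 allylic alcohol
Product: 4 (1S,2R,4aS,8aR)-4a-methyl-2-(propan-2-yl)decahydronaphthalene-1,2,8a-triol (all three OH β), via osmate ester 3 (not isolated)
Conditions: OsO4 (1.05 equiv), TMEDA, CH2Cl2, −78 °C; then aq Na2SO3, THF, reflux
Reagents that add atoms: osmium tetroxide, O=[Os](=O)(=O)=O
Why: Hydrogen-bond-directed syn-dihydroxylation of a cyclic allylic alcohol, in which the half-chair with equatorial isopropyl presents a pseudoaxial β-hydroxyl that binds the OsO4·TMEDA complex and delivers it to the β face of the only alkene, so that both new C–O bonds are cis to O-2 and to the angular methyl group.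

Step 3
Reactants: 4 all-cis triol
Product: 5 (1S,2R,4aS,8aR)-2,8a-dihydroxy-4a-methyl-2-(propan-2-yl)decahydronaphthalen-1-yl methanesulfonate
Conditions: MsCl (1.1 equiv), Et3N, CH2Cl2, −20 °C
Reagents that add atoms: methanesulfonyl chloride, CS(=O)(=O)Cl
Why: Sulfonylation through sulfene takes the only secondary hydroxyl because the two flanking tertiary carbinols are too hindered at this temperature, and no stereocentre is touched.

Step 4
Reactants: 5 dihydroxy mesylate
Product: 6 (3R,3aR,8aS)-3-hydroxy-8a-methyl-3-(propan-2-yl)octahydroazulen-4(1H)-one (trans-fused with 3β-OH and 3aα-H)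
Conditions: Et3Al (3 equiv), CH2Cl2, −78 to −20 °C; then H2O
Reagents that add atoms: none
Why: Et3Al turns both tertiary hydroxyls into aluminium alkoxides and pulls on the sulfonate, and as the C1–O bond breaks the C4a–C8a σ bond, antiperiplanar to the equatorial mesylate in the cis-decalin chair–chair form that keeps the isopropyl group equatorial, moves its C4a end from C8a to C1 while the C8a alkoxide becomes the ketone. The closest known reaction type is the semipinacol (pinacol-type) rearrangement of vicinal cis-diol monosulfonates, the classical decalin-to-hydroazulene conversion, here in its organoaluminium-promoted form. No ring is closed by a cyclisation: the one suprafacial 1,2-alkyl shift expels C8a from the ring C1–C2–C3–C4–C4a–C8a (ring contraction, six to five, giving the cyclopentane) and inserts C1 into the other cyclohexane (ring expansion, six to seven, giving the cycloheptanone). The only new stereocentre, C3a, forms by inversion at the mesylate carbon, so the β-mesylate gives α-H and the trans ring fusion, the migrating quaternary carbon keeps its configuration and the C3 carbinol carbon is not touched. The step needs C4a and not C3 to migrate, since the C2–C3 bond is antiperiplanar too and could be pushed by the C2 alkoxide; the substrate secures this because the fully substituted C4a is a far better migrating group than a CH2 and its shift relieves the 1,3-diaxial oxygen pair and the crowded cis-decalin junction, while C8 on C8a is gauche to the mesylate and cannot shift. The product stays a chelated aluminium aldolate until the cold quench, which blocks retro-aldol opening and epimerisation at C3a.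

Step 5
Reactants: 6 β-hydroxy cycloheptanone
Product: 7 (3R,3aR,8aS)-3-hydroxy-8a-methyl-3-(propan-2-yl)-2,3,3a,7,8,8a-hexahydroazulen-4(1H)-one
Conditions: IBX (1.3 equiv), DMSO, 65 °C
Reagents that add atoms: none
Why: IBX dehydrogenation of a ketone through its enol, which can only give the C5–C6 alkene because the other α-carbon, C3a, has no hydrogen on either further neighbour (C3 and C8a are fully substituted), and the tertiary alcohol is inert to the oxidant.

Step 6
Reactants: 7 cycloheptenone
Product: 9 (3R,3aR,8aS)-3-hydroxy-6,8a-dimethyl-3-(propan-2-yl)-2,3,3a,7,8,8a-hexahydroazulen-4(1H)-one, via silyl enol ether 8 (not isolated)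
Conditions: MeMgBr (2.5 equiv), CuBr·SMe2 (cat.), TMSCl, THF, −78 °C; aq NaHCO3; then Pd(OAc)2 (cat.), O2, DMSO, 25 °C
Reagents that add atoms: methylmagnesium bromide, C[Mg]Br
Why: Copper-catalysed conjugate addition of the Grignard reagent at C6 with chlorosilane trapping (the first equivalent only deprotonates the tertiary hydroxyl), followed by Saegusa–Ito oxidation of the regiodefined silyl enol ether, restores the C5–C6 double bond and thereby erases the transient C6 stereocentre.

Step 7
Reactants: 9 β-methyl enone
Product: 10 (3R,3aR,8aR)-3-hydroxy-6,8a-dimethyl-3-(propan-2-yl)-1,2,3,3a,8,8a-hexahydroazulene-4,7-dione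
Conditions: dirhodium tetrakis(caprolactamate) Rh2(cap)4 (1 mol %), t-BuOOH (70% in water), ClCH2CH2Cl, 40 °C
Reagents that add atoms: tert-butyl hydroperoxide, CC(C)(C)OO
Why: Dirhodium-catalysed allylic (γ) C–H oxidation of an enone to the 1,4-enedione, in which the tert-butylperoxyl radical takes a hydrogen from the ring methylene C7 in preference to the C6 methyl group (secondary against primary C–H) and the mixed peroxide collapses to the ketone.

Step 8
Reactants: 10 β-hydroxy enedione; 11 4-[(tert-butyldimethylsilyl)oxy]benzaldehyde
Product: 13 (3R,3aS,4S,8aR)-4-hydroxy-6,8a-dimethyl-7-oxo-3-(propan-2-yl)-1,2,3,3a,4,7,8,8a-octahydroazulen-3-yl 4-hydroxybenzoate, via silyl-protected ester 12 (not isolated)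
Conditions: SmI2 (0.3 equiv, aged with 11 until decolourised), 11 (4 equiv), THF, −10 °C; then HF·pyridine, 0 °C
Reagents that add atoms: none
Why: Proposed new method: the Evans–Tishchenko reaction, established for secondary β-hydroxy ketones, is applied to a tertiary carbinol; the trivalent samarium alkoxide of O-3 adds to aldehyde 11, the samarium-bound hemiacetal chelates the C4 carbonyl and passes its hydride through a six-membered transition state to the face of C4 that looks at C3–O, so that H-4 ends cis to C3 on the seven-membered ring (4α-OH, 4S); only the ketone β to the hydroxyl can be reached, so the C7 carbonyl survives, the acyl group is left on the hindered tertiary oxygen, and base-free HF·pyridine then frees the phenol without acyl migration; the closest known reaction type is the samarium-catalysed Evans–Tishchenko reduction of secondary β-hydroxy ketones with aromatic aldehydes.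

Compound list
1 | (S)-4a-methyl-4,4a,5,6,7,8-hexahydronaphthalen-2(3H)-one | C[C@]12CCC(=O)C=C1CCCC2 | starting material
2 | (2R,4aS)-4a-methyl-2-(propan-2-yl)-2,3,4,4a,5,6,7,8-octahydronaphthalen-2-ol | C[C@]12CC[C@@](O)(C(C)C)C=C1CCCC2 | intermediate
3 | cyclic dioxo(TMEDA)osmium 1β,8aβ-diolate (hexavalent osmium ester of triol 4) | C[C@]12CC[C@@](O)(C(C)C)[C@@H]3O[Os-2]4(=O)(=O)([N+](C)(C)CC[N+]4(C)C)O[C@]13CCCC2 | intermediate
4 | (1S,2R,4aS,8aR)-4a-methyl-2-(propan-2-yl)decahydronaphthalene-1,2,8a-triol | C[C@]12CC[C@@](O)(C(C)C)[C@H](O)[C@@]1(O)CCCC2 | intermediate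
5 | (1S,2R,4aS,8aR)-2,8a-dihydroxy-4a-methyl-2-(propan-2-yl)decahydronaphthalen-1-yl methanesulfonate | C[C@]12CC[C@@](O)(C(C)C)[C@H](OS(C)(=O)=O)[C@@]1(O)CCCC2 | intermediate
6 | (3R,3aR,8aS)-3-hydroxy-8a-methyl-3-(propan-2-yl)octahydroazulen-4(1H)-one | C1CC(=O)[C@@H]2[C@](C)(CC[C@@]2(O)C(C)C)CC1 | intermediate
7 | (3R,3aR,8aS)-3-hydroxy-8a-methyl-3-(propan-2-yl)-2,3,3a,7,8,8a-hexahydroazulen-4(1H)-one | C1=CC(=O)[C@@H]2[C@](C)(CC[C@@]2(O)C(C)C)CC1 | intermediate
8 | 6,8a-dimethyl-3-(propan-2-yl)-4-(trimethylsilyloxy)-1,2,3,3a,6,7,8,8a-octahydroazulen-3-ol (C3, C3a, C8a as in 7; C6 undefined) | CC1C=C(O[Si](C)(C)C)[C@@H]2[C@](C)(CC[C@@]2(O)C(C)C)CC1 | intermediate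
9 | (3R,3aR,8aS)-3-hydroxy-6,8a-dimethyl-3-(propan-2-yl)-2,3,3a,7,8,8a-hexahydroazulen-4(1H)-one | CC1=CC(=O)[C@@H]2[C@](C)(CC[C@@]2(O)C(C)C)CC1 | intermediate
10 | (3R,3aR,8aR)-3-hydroxy-6,8a-dimethyl-3-(propan-2-yl)-1,2,3,3a,8,8a-hexahydroazulene-4,7-dione | CC1=CC(=O)[C@@H]2[C@](C)(CC[C@@]2(O)C(C)C)CC1=O | intermediate
11 | 4-[(tert-butyldimethylsilyl)oxy]benzaldehyde | CC(C)(C)[Si](C)(C)Oc1ccc(C=O)cc1 | starting material
12 | (3R,3aS,4S,8aR)-4-hydroxy-6,8a-dimethyl-7-oxo-3-(propan-2-yl)-1,2,3,3a,4,7,8,8a-octahydroazulen-3-yl 4-[(tert-butyldimethylsilyl)oxy]benzoate | CC1=C[C@H](O)[C@@H]2[C@](C)(CC[C@@]2(OC(=O)c2ccc(O[Si](C)(C)C(C)(C)C)cc2)C(C)C)CC1=O | intermediate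
13 | (3R,3aS,4S,8aR)-4-hydroxy-6,8a-dimethyl-7-oxo-3-(propan-2-yl)-1,2,3,3a,4,7,8,8a-octahydroazulen-3-yl 4-hydroxybenzoate | CC1=C[C@H](O)[C@@H]2[C@](C)(CC[C@@]2(OC(=O)c2ccc(O)cc2)C(C)C)CC1=O | target

Total steps: 8. Longest linear sequence: 8 steps (1 to 13).

Steps most likely to fail

Step 8 (carries the label). Three processes can defeat it:
- The tertiary samarium aldolate may open by retro-aldol cleavage faster than it adds to the electron-rich aldehyde.
- Residual divalent samarium may reduce the enedione by electron transfer.
- The acyl group may wander to O-4.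

The fallback uses known chemistry only, sets out from 10 and comes back at 13. Hydroxyl-directed Evans–Saksena reduction of 10 (Me4NBH(OAc)3, MeCN/AcOH, −20 °C) uses the same internal hydride delivery, leaves the C7 carbonyl alone and gives the 3,4-diol F1. TESCl and imidazole silylate only the secondary allylic hydroxyl to give the 4-O-triethylsilyl ether F2. The tertiary hydroxyl is then acylated with 4-(tert-butyldimethylsilyloxy)benzoyl chloride (DMAP, Et3N, toluene, 80 °C) to the bis-silylated ester F3. HF·pyridine removes both silyl groups to give 13.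

Step 7. Hydrogen abstraction may take place at the C6 methyl group, conversion of the electron-poor enone may stall, or the peroxide may epoxidise the enone. The fallback replaces C–H oxidation by a vinylogous Rubottom oxidation, sets out from 9 and comes back at 10. TMSOTf and Et3N give the linear, endocyclic bis-silylated dienol ether F4. mCPBA (NaHCO3, CH2Cl2, 0 °C) attacks its electron-rich C7 terminus, and a mild acidic work-up gives the 7-hydroxy enone F5. MnO2 oxidises this unhindered allylic alcohol to 10.

Step 2. The bulky osmium–diamine complex may react sluggishly at an alkene flanked by two fully substituted carbons, or it may attack the α face. The fallback gives up facial control and relies on stereoconvergence, sets out from 2 and comes back at 6.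
- Catalytic OsO4 with NMO attacks anti to the allylic hydroxyl and the angular methyl group and gives the 1α,8aα-diol F6, a trans-decalin.
- MsCl and Et3N give the equatorial 1α-mesylate F7, whose C–O bond is again antiperiplanar to C4a–C8a.
- KOt-Bu in THF triggers the same 1,2-shift and gives the cis-fused ketone F8.
- The same base epimerises the acidic C3a to the trans-fused 6. This isomer should be the more stable one because C4 is then trans to the isopropyl group and can accept a hydrogen bond from the C3 hydroxyl.

Both faces of the alkene therefore lead to 6.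

Further compounds
F1 | step 8 | (3R,3aS,4S,8aR)-3,4-dihydroxy-6,8a-dimethyl-3-(propan-2-yl)-1,2,3,3a,4,8a-hexahydroazulen-7(8H)-one | CC1=C[C@H](O)[C@@H]2[C@](C)(CC[C@@]2(O)C(C)C)CC1=O
F2 | step 8 | 4-O-triethylsilyl ether of F1 | CC1=C[C@H](O[Si](CC)(CC)CC)[C@@H]2[C@](C)(CC[C@@]2(O)C(C)C)CC1=O
F3 | step 8 | 4-O-triethylsilyl ether of 12 (bis-silylated ester) | CC1=C[C@H](O[Si](CC)(CC)CC)[C@@H]2[C@](C)(CC[C@@]2(OC(=O)c2ccc(O[Si](C)(C)C(C)(C)C)cc2)C(C)C)CC1=O
F4 | step 7 | 3,4-bis(trimethylsilyloxy)-6,8a-dimethyl-3-(propan-2-yl)-1,2,3,3a,8,8a-hexahydroazulene (4,6-diene) | CC1=CC[C@@]2(C)CC[C@@](O[Si](C)(C)C)(C(C)C)[C@@H]2C(O[Si](C)(C)C)=C1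
F5 | step 7 | 3,7-dihydroxy-6,8a-dimethyl-3-(propan-2-yl)-2,3,3a,7,8,8a-hexahydroazulen-4(1H)-one (C7 undefined) | CC1=CC(=O)[C@@H]2[C@](C)(CC[C@@]2(O)C(C)C)CC1O
F6 | step 2 | (1R,2R,4aS,8aS)-4a-methyl-2-(propan-2-yl)decahydronaphthalene-1,2,8a-triol | C[C@]12CC[C@@](O)(C(C)C)[C@@H](O)[C@]1(O)CCCC2
F7 | step 2 | (1R,2R,4aS,8aS)-2,8a-dihydroxy-4a-methyl-2-(propan-2-yl)decahydronaphthalen-1-yl methanesulfonate | C[C@]12CC[C@@](O)(C(C)C)[C@@H](OS(C)(=O)=O)[C@]1(O)CCCC2
F8 | step 2 | (3R,3aS,8aS)-3-hydroxy-8a-methyl-3-(propan-2-yl)octahydroazulen-4(1H)-one (cis-fused) | C1CC(=O)[C@H]2[C@](C)(CC[C@@]2(O)C(C)C)CC1
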